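The side chain is cut at C11–C1′ into a drimane C11 aldehyde and a chiral cyclopentenone, and the drimane core is cut back to an open farnesyl chain. In the key step a drimenol synthase folds (2E,6E)-farnesyl diphosphate chair–chair and in one operation forms C4–C5 and C9–C10, closes rings A and B as a trans-decalin, fixes C5, C9 and C10, leaves the alkene at C7=C8 and frees the C11 alcohol. The feature exploited is that rings A/B are a folded all-E farnesyl chain and that C7=C8 lies next to the β-CH2OH on C9, which later guides oxygen to the hindered β face of C8. The precursor is the acyclic C15 allylic diphosphate.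

Key step: step 3

Atom labels: drimane numbering C1–C15 (C11 is the exocyclic carbon on C9, C12 the methyl on C8). In the five-membered ring, C1′ is bonded to C11, C2′ is the oxygen-bearing neighbour, then C3′, C4′ (second oxygen-bearing carbon) and C5′ (chlorine-bearing carbon).

Assumption: 3, 4 and 5 are drawn as free acids but handled as ammonium or magnesium salts in water, and the dione 20 is taken to rest as the C2′ enol drawn for the target.

Step 1
Reactants: 1 (2E,6E)-farnesol
Product: 2 (2E,6E)-farnesyl chloride
Conditions: NCS, Me2S, CH2Cl2, −30 to 0 °C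
Reagents that add atoms: N-chlorosuccinimide, O=C1CCC(=O)N1Cl
Why: Corey–Kim-type chlorination, in which chloride displaces the alkoxysulfonium salt of the primary allylic alcohol by SN2 under cold, neutral conditions, so neither the position nor the E geometry of the alkenes should change.

Step 2
Reactants: 2 (2E,6E)-farnesyl chloride
Product: 3 (2E,6E)-farnesyl diphosphate
Conditions: (n-Bu4N)3HP2O7, MeCN, rt; Dowex 50W-X8 (NH4+ form); cellulose chromatography
Reagents that add atoms: tris(tetrabutylammonium) hydrogen diphosphate, CCCC[N+](CCCC)(CCCC)CCCC.CCCC[N+](CCCC)(CCCC)CCCC.CCCC[N+](CCCC)(CCCC)CCCC.OP([O-])(=O)OP([O-])([O-])=O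
Why: SN2 displacement of a primary allylic chloride by the diphosphate anion in a dipolar aprotic solvent is the standard entry to allylic diphosphates and leaves both E alkenes untouched.

Step 3
Reactants: 3 (2E,6E)-farnesyl diphosphate
Product: 6 (−)-drimenol, via drimenyl diphosphate 4 (not isolated), via drimenyl phosphate 5 (not isolated)
Conditions: recombinant bifunctional drimenol synthase (class two cyclase domain fused to a phosphatase domain, Aquimarina spongiae enzyme from E. coli), MgCl2, HEPES pH 7.5, 30 °C, slow feed of 3, pentane overlay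
Reagents that add atoms: none
Why: The catalytic aspartic acid of the cyclase domain protonates C3 of the terminal alkene, the C4 cation is captured by C5 of the central alkene, the new C10 cation by C9 of the proximal alkene, and the C8 cation loses a C7 proton to give 4, after which the phosphatase domain takes off the two phosphate groups in turn by P–O cleavage so that O11 stays on C11. The closest known reaction type is the proton-initiated cation–alkene polycyclisation run by class two terpene cyclases, and 3 is the native substrate of this enzyme. Ring A closes 6-endo-trig (bond C4–C5) and ring B closes 6-endo-trig (bond C9–C10), each as an anti addition across an E alkene. C5 and C10 are set by the E geometry of the central alkene in a chair fold (H5 and the C10 methyl trans), C9 by the E geometry of the proximal alkene in the second chair (C11 equatorial and β), and the absolute sense (5S,9S,10S) by the chiral pocket, which admits only one of the two mirror-image chair–chair folds. The step needs protonation at the distal alkene only, no ionisation of the allylic diphosphate, and loss of the C7 proton rather than a C9 or C12 proton. In the substrate the electron-rich isopropylidene end is the most basic site, the alkene next to the electron-withdrawing diphosphate is the least nucleophilic and so reacts last, and the Mg2+-bound diphosphate anchors the chain so that the enzyme base sits next to C7.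

Step 4
Reactants: 6 (−)-drimenol
Product: 7 7β,8β-epoxydriman-11-ol
Conditions: VO(acac)2 (cat.), t-BuOOH, toluene, 0 °C to rt
Reagents that add atoms: tert-butyl hydroperoxide, CC(C)(C)OO
Why: Hydroxyl-directed vanadium-catalysed epoxidation of a homoallylic alcohol, in which the C11 alkoxide binds the vanadium peroxide and, being β on C9, hands oxygen to the β face of C7=C8, overriding the α preference of undirected peracids and setting C8 (O β, methyl α) and, for the moment, C7.

Step 5
Reactants: 7 7β,8β-epoxydriman-11-ol
Product: 8 driman-8β,11-diol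
Conditions: LiAlH4, THF, reflux; then H2O, aq. NaOH
Reagents that add atoms: none
Why: Fürst–Plattner (trans-diaxial) hydride opening, in which hydride attacks the less substituted C7 along the axial α trajectory and the C8–O bond is not broken, so oxygen stays as the axial 8β tertiary alcohol and C7 becomes CH2.

Step 6
Reactants: 8 driman-8β,11-diol
Product: 9 8β,11-bis(triethylsilyloxy)drimane
Conditions: Et3SiOTf, 2,6-lutidine, CH2Cl2, 0 °C to rt
Reagents that add atoms: triethylsilyl triflate, CC[Si](CC)(CC)OS(=O)(=O)C(F)(F)F
Why: Silylation with a silyl triflate and a hindered pyridine base is strong enough for the axial tertiary 8β-OH as well as the primary C11-OH, and no stereocentre is involved.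

Step 7
Reactants: 9 8β,11-bis(triethylsilyloxy)drimane
Product: 10 8β-(triethylsilyloxy)driman-11-al
Conditions: (COCl)2, DMSO, CH2Cl2, −78 to −35 °C; Et3N, −78 to 0 °C
Reagents that add atoms: none
Why: Swern oxidation applied directly to a silyl ether, in which the chlorosulfonium reagent exchanges only with the primary triethylsilyl ether and the alkoxysulfonium salt collapses to the aldehyde while the tertiary silyl ether stays, and the formyl group is already equatorial on C9, so short contact with Et3N should not epimerise it.

Step 8
Reactants: 11 (R)-4-(tert-butyldimethylsilyloxy)cyclopent-2-enone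
Product: 12 (R)-4-(tert-butyldimethylsilyloxy)-2-iodocyclopent-2-enone
Conditions: I2, pyridine, CH2Cl2, 0 °C to rt
Reagents that add atoms: iodine, II
Why: α-Iodination of an enone by pyridine addition, iodination of the enolate and loss of pyridine, a sequence that does not involve C4, which keeps its R configuration.

Step 9
Reactants: 12 (R)-4-(tert-butyldimethylsilyloxy)-2-iodocyclopent-2-enone
Product: 13 (R)-8-(tert-butyldimethylsilyloxy)-6-iodo-1,4-dioxaspiro[4.4]non-6-ene
Conditions: (Me3SiOCH2)2, Me3SiOTf (cat.), CH2Cl2, −78 to −20 °C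
Reagents that add atoms: 1,2-bis(trimethylsilyloxy)ethane, C[Si](C)(C)OCCO[Si](C)(C)C
Why: Noyori ketalisation masks the ketone under cold, aprotic conditions without moving the alkene or expelling the allylic silyloxy group.

Step 10
Reactants: 13 (R)-8-(tert-butyldimethylsilyloxy)-6-iodo-1,4-dioxaspiro[4.4]non-6-ene; 10 8β-(triethylsilyloxy)driman-11-al
Product: 16 (4R)-4-(tert-butyldimethylsilyloxy)-2-[(11R)-11-hydroxy-8β-(triethylsilyloxy)driman-11-yl]cyclopent-2-enone, via vinyllithium 14 (not isolated), via ketal carbinol 15 (not isolated)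
Conditions: 13, t-BuLi (2 equiv), Et2O, −78 °C; 10, −78 to −40 °C; then aq. oxalic acid, THF, rt
Reagents that add atoms: water, O
Why: Iodine–lithium exchange gives an α-ketovinyl anion equivalent that adds irreversibly (1,2-addition) to the hindered aldehyde and mild acid then frees the enone; in the reactive rotamer C=O eclipses H9 and the formyl H sits between the axial C10 methyl and O8, so the nucleophile should enter Felkin–Anh-like from the C1/C10 side, anti to C8 with its bulky 8β-OSiEt3, which sets C11 as R.

Step 11
Reactants: 16 (4R)-4-(tert-butyldimethylsilyloxy)-2-[(11R)-11-hydroxy-8β-(triethylsilyloxy)driman-11-yl]cyclopent-2-enone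
Product: 18 (2E,3R,4R)-4-(tert-butyldimethylsilyloxy)-3-chloro-2-[8β-(triethylsilyloxy)driman-11-ylidene]cyclopentanone, via chlorosulfite 17 (not isolated)
Conditions: SOCl2 (1.1 equiv), Et2O, −40 to 0 °C
Reagents that add atoms: thionyl chloride, O=S(Cl)Cl
Why: SNi′ collapse of the chlorosulfite of a Morita–Baylis–Hillman-type allylic alcohol passes chlorine suprafacially from O11 to C5′ through a six-membered array while C11=C1′ forms; for the 11R carbinol the rotamer leading to the E alkene (C9 beside the flat C2′ carbonyl, H11 toward C5′) holds the chlorosulfite on the ring face opposite the C4′ silyloxy group, whereas the Z-forming rotamer would have to deliver chlorine syn to that group and against the C1/C12 flanks of C9, so C11 and C4′ act together to give the E alkene and 5′R.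

Step 12
Reactants: 18 (2E,3R,4R)-4-(tert-butyldimethylsilyloxy)-3-chloro-2-[8β-(triethylsilyloxy)driman-11-ylidene]cyclopentanone
Product: 19 (2E,3R,4R)-3-chloro-4-hydroxy-2-(8β-hydroxydriman-11-ylidene)cyclopentanone
Conditions: HF·pyridine, pyridine, MeCN, 0 °C to rt
Reagents that add atoms: none
Why: Buffered HF desilylation, the usual method for base-sensitive β-hydroxy ketones, cleaves both ethers at silicon, so C8 and C4′ keep their configuration and the allylic chloride should be spared.

Step 13
Reactants: 19 (2E,3R,4R)-3-chloro-4-hydroxy-2-(8β-hydroxydriman-11-ylidene)cyclopentanone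
Product: 21 (4E,5R)-5-chloro-3-hydroxy-4-(8β-hydroxydriman-11-ylidene)cyclopent-2-enone, via diketone tautomer 20 (not isolated)
Conditions: IBX, DMSO, rt
Reagents that add atoms: none
Why: IBX oxidation of a β-hydroxy ketone to the 1,3-diketone is neutral and base-free, cannot touch the tertiary 8β-OH, removes the auxiliary C4′ stereocentre without disturbing C5′ or the alkene, and the dione should enolise at C2′ to the linearly conjugated form.

Compound list
1 | (2E,6E)-farnesol | CC(C)=CCC/C(C)=C/CC/C(C)=C/CO | starting material
2 | (2E,6E)-farnesyl chloride | CC(C)=CCC/C(C)=C/CC/C(C)=C/CCl | intermediate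
3 | (2E,6E)-farnesyl diphosphate | CC(C)=CCC/C(C)=C/CC/C(C)=C/COP(O)(=O)OP(O)(O)=O | intermediate
4 | drimenyl diphosphate | CC1(C)CCC[C@]2(C)[C@@H](COP(O)(=O)OP(O)(O)=O)C(C)=CC[C@@H]12 | intermediate
5 | drimenyl phosphate | CC1(C)CCC[C@]2(C)[C@@H](COP(O)(O)=O)C(C)=CC[C@@H]12 | intermediate
6 | (−)-drimenol (H5 α, H9 α, C10 methyl β) | CC1(C)CCC[C@]2(C)[C@@H](CO)C(C)=CC[C@@H]12 | intermediate
7 | 7β,8β-epoxydriman-11-ol | CC1(C)CCC[C@]2(C)[C@@H](CO)[C@@]3(C)O[C@H]3C[C@@H]12 | intermediate
8 | driman-8β,11-diol | CC1(C)CCC[C@]2(C)[C@@H](CO)[C@@](C)(O)CC[C@@H]12 | intermediate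
9 | 8β,11-bis(triethylsilyloxy)drimane | CC1(C)CCC[C@]2(C)[C@@H](CO[Si](CC)(CC)CC)[C@@](C)(O[Si](CC)(CC)CC)CC[C@@H]12 | intermediate
10 | 8β-(triethylsilyloxy)driman-11-al | CC1(C)CCC[C@]2(C)[C@@H](C=O)[C@@](C)(O[Si](CC)(CC)CC)CC[C@@H]12 | intermediate
11 | (R)-4-(tert-butyldimethylsilyloxy)cyclopent-2-enone | O=C1C=C[C@H](O[Si](C)(C)C(C)(C)C)C1 | starting material
12 | (R)-4-(tert-butyldimethylsilyloxy)-2-iodocyclopent-2-enone | O=C1C(I)=C[C@H](O[Si](C)(C)C(C)(C)C)C1 | intermediate
13 | (R)-8-(tert-butyldimethylsilyloxy)-6-iodo-1,4-dioxaspiro[4.4]non-6-ene | IC1=C[C@H](O[Si](C)(C)C(C)(C)C)CC12OCCO2 | intermediate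
14 | vinyllithium from 13 | [Li]C1=C[C@H](O[Si](C)(C)C(C)(C)C)CC12OCCO2 | intermediate
15 | (11R)-ketal carbinol (ethylene ketal of 16) | CC1(C)CCC[C@]2(C)[C@@H]([C@@H](O)C3=C[C@H](O[Si](C)(C)C(C)(C)C)CC34OCCO4)[C@@](C)(O[Si](CC)(CC)CC)CC[C@@H]12 | intermediate
16 | (4R)-4-(tert-butyldimethylsilyloxy)-2-[(11R)-11-hydroxy-8β-(triethylsilyloxy)driman-11-yl]cyclopent-2-enone | CC1(C)CCC[C@]2(C)[C@@H]([C@@H](O)C3=C[C@H](O[Si](C)(C)C(C)(C)C)CC3=O)[C@@](C)(O[Si](CC)(CC)CC)CC[C@@H]12 | intermediate
17 | C11 chlorosulfite of 16 | CC1(C)CCC[C@]2(C)[C@@H]([C@@H](OS(Cl)=O)C3=C[C@H](O[Si](C)(C)C(C)(C)C)CC3=O)[C@@](C)(O[Si](CC)(CC)CC)CC[C@@H]12 | intermediate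
18 | (2E,3R,4R)-4-(tert-butyldimethylsilyloxy)-3-chloro-2-[8β-(triethylsilyloxy)driman-11-ylidene]cyclopentanone | CC1(C)CCC[C@]2(C)[C@@H](/C=C3\C(=O)C[C@@H](O[Si](C)(C)C(C)(C)C)[C@@H]3Cl)[C@@](C)(O[Si](CC)(CC)CC)CC[C@@H]12 | intermediate
19 | (2E,3R,4R)-3-chloro-4-hydroxy-2-(8β-hydroxydriman-11-ylidene)cyclopentanone | CC1(C)CCC[C@]2(C)[C@@H](/C=C3\C(=O)C[C@@H](O)[C@@H]3Cl)[C@@](C)(O)CC[C@@H]12 | intermediate
20 | (4E,5R)-5-chloro-4-(8β-hydroxydriman-11-ylidene)cyclopentane-1,3-dione | CC1(C)CCC[C@]2(C)[C@@H](/C=C3\C(=O)CC(=O)[C@@H]3Cl)[C@@](C)(O)CC[C@@H]12 | intermediate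
21 | (4E,5R)-5-chloro-3-hydroxy-4-(8β-hydroxydriman-11-ylidene)cyclopent-2-enone (CNP0279879.2) | CC1(C)CCC[C@]2(C)[C@@H](/C=C3\C(O)=CC(=O)[C@@H]3Cl)[C@@](C)(O)CC[C@@H]12 | target

Total step count: 13. Longest linear sequence: 11 steps (steps 1–7 and 10–13). Steps 8 and 9 build the ring fragment in parallel.

Steps most likely to fail

1. Step 11.
- Risk: the suprafacial pathway may leak into an ionic one with free chloride. That would uncouple the alkene geometry from C11 and erode E selectivity. The HCl formed may also trigger β-elimination of the C4′ silyloxy group.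
- Fallback: it sets out from 16 and comes back at 18, and it separates the two tasks.
- The alcohol is converted into the C11 methanesulfonate F4 (MsCl, Et3N, CH2Cl2, −40 °C) and treated with LiCl in THF/DMF.
- Chloride then enters C5′ as an external nucleophile by addition–elimination, and its face is governed only by the C4′ silyloxy group (trans entry), whatever the C11 configuration.
- The part of the product obtained as the Z-alkylidene isomer F5 is irradiated at 350 nm in MeCN (E/Z photoisomerisation of an alkylidene ketone). 18 is separated by chromatography and F5 is recycled.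

2. Step 10.
- Risk: facial selectivity at the formyl group may be poor, since both flanks of C9 are quaternary, and enolisation of the hindered aldehyde may compete.
- Fallback: it sets out from 15 and comes back at 15, which then goes on to 16.
- The addition is quenched with aq. NH4Cl and the C11-epimeric carbinols are isolated. They are oxidised with Dess–Martin periodinane to the C11 ketone F3.
- The configuration is then set by reagent control in a Corey–Bakshi–Shibata reduction (BH3·SMe2), using the catalyst enantiomer that sends hydride to the Si face of C11.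
- The resulting 11R carbinol 15 is hydrolysed with aq. oxalic acid to 16.

3. Step 4.
- Risk: undirected α-face oxygen transfer may compete, because the axial C10 methyl screens the β face of C8.
- Fallback: it sets out from 6 and comes back at 7, and it uses the intrinsic α preference instead of opposing it.
- Boc2O and DMAP give tert-butyl drimenyl carbonate F1.
- I2 in MeCN at −20 °C forms the iodonium ion on the open α face. The carbonate oxygen opens it at C8 from the β face (trans-diaxial, 6-exo iodocarbonate cyclisation) to give the cyclic iodocarbonate F2.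
- K2CO3 in MeOH cleaves the carbonate, and the 8β alkoxide displaces the antiperiplanar 7α iodide, closing the β epoxide 7.

Further compounds
F1 | step 4 | tert-butyl drimenyl carbonate | CC1(C)CCC[C@]2(C)[C@@H](COC(=O)OC(C)(C)C)C(C)=CC[C@@H]12
F2 | step 4 | 7α-iododrimane-8β,11-diyl carbonate | CC1(C)CCC[C@]2(C)[C@H]3COC(=O)O[C@@]3(C)[C@H](I)C[C@@H]12
F3 | step 10 | C11 ketone derived from 15 | CC1(C)CCC[C@]2(C)[C@@H](C(=O)C3=C[C@H](O[Si](C)(C)C(C)(C)C)CC34OCCO4)[C@@](C)(O[Si](CC)(CC)CC)CC[C@@H]12
F4 | step 11 | C11 methanesulfonate of 16 | CC1(C)CCC[C@]2(C)[C@@H]([C@@H](OS(C)(=O)=O)C3=C[C@H](O[Si](C)(C)C(C)(C)C)CC3=O)[C@@](C)(O[Si](CC)(CC)CC)CC[C@@H]12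
F5 | step 11 | Z-alkylidene isomer of 18 | CC1(C)CCC[C@]2(C)[C@@H](/C=C3/C(=O)C[C@@H](O[Si](C)(C)C(C)(C)C)[C@@H]3Cl)[C@@](C)(O[Si](CC)(CC)CC)CC[C@@H]12
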